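(The earlier runs and the new flask stem from a simulated flask with constants of no real substance.)

- The constants of the steps were hidden from me, so I rested my choice for the next flask, to raise the free catalyst above 0.12 mol% or keep it there, on the ash run.

the same everywhere: left-handed substrate 0.58 M; right-handed substrate 0.58 M; free catalyst 0.12 mol%

| run | reagent | impurity | remark | time |
|---|---|---|---|---|
| ash | 2 equiv | 0.32 mM | run made earlier |  |
| flask | 2.00 equiv | 0.16 mM |  | 1.0 h |

ash run (percent of the left-handed substrate and right-handed substrate together charged)

| time / min | right-handed substrate / % | left-handed substrate / % |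
|---|---|---|
| 0.500 | 50.0 | 44.9 |
| 0.833 | 49.1 | 42.8 |
| 1.50 | 48.6 | 38.1 |
| 3.00 | 47.4 | 31.1 |
| 6.00 | 45.9 | 20.0 |

(scatter of a reading: 0.3 percentage points)

- free catalyst is single-handed; left-handed substrate and right-handed substrate are mirror images of each other, charged as a racemate, each of them at the stated concentration
- steps that have been proposed: reagent <-> dormant form; free catalyst + right-handed substrate <-> catalyst intermediate B; free catalyst + impurity -> spent catalyst; left-handed product <-> right-handed product; reagent + catalyst intermediate B -> free catalyst + right-handed product; free catalyst + left-handed substrate <-> catalyst intermediate A; reagent + catalyst intermediate A -> free catalyst + left-handed product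
- no earlier run changes the charge of impurity; that part of a forecast is a guess

* whether the excess of right-handed substrate over left-handed substrate among what is left of the two reaches 80 % by 1.0 h (yes / no)
* the highest excess of right-handed substrate over left-handed substrate among what is left of the two up to 1.0 h

- I worked in powers of ten. Let ρ be left-handed substrate over right-handed substrate, which is one at the racemic charge.
- In the ash run, ρ went from 0.898 at 0.500 min to 0.436 at 6.00 min, which gives 3.43 h⁻¹. I call this reading, with the scatter of its two end points in it, G, the powers of ten by which ρ falls per unit time.
- An excess of 80 % means ρ = 0.111, a fall of 0.954 powers of ten. At pace G that takes 0.279 h, which is shorter than the 1.0 h allowed.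
- Held for the whole 1.0 h, G gives ρ = 3.75 × 10⁻⁴, an excess of 99.9 %.
- The flask carries 0.16 mM of impurity, half of the ash run's 0.32 mM. No earlier run changes that charge, so carrying G over is a guess.
- I decided to keep the free catalyst at 0.12 mol%, run the full 1.0 h, and sample near 0.279 h.
- The forecast said yes with a top of 99.9 %, on the ground that “The substrates do not racemise, so the excess keeps rising”.
- The flask gave yes with a top of 99.9 %. The excess reached 80 % at 0.212 h, with right-handed substrate at 38.8 % of both substrates charged, against 20.7 % at 1.00 h. At that last time left-handed substrate stood at 0.0104 %, so ρ had fallen 3.30 powers of ten, against the 3.43 that G gives.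

    reagent ⇌ dormant form (K = 0.180, k = 0.0240 s⁻¹)
    free catalyst + right-handed substrate ⇌ catalyst intermediate B (K = 0.490 M⁻¹, k = 33.0 M⁻¹ s⁻¹)
    free catalyst + impurity → spent catalyst (k = 220 M⁻¹ s⁻¹)
    left-handed product ⇌ right-handed product (k = 0.00240 s⁻¹)
    reagent + catalyst intermediate B → free catalyst + right-handed product (k = 3.60 M⁻¹ s⁻¹)
    free catalyst + left-handed substrate ⇌ catalyst intermediate A (K = 2.10 M⁻¹, k = 590 M⁻¹ s⁻¹)
    reagent + catalyst intermediate A → free catalyst + left-handed product (k = 8.00 M⁻¹ s⁻¹)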